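# Proposed total synthesis of 5,7,3',5'-tetrahydroxy-3,6,8,4'-tetramethoxyflavone (15)

## The problem

The target 15, 5,7-dihydroxy-2-(3,5-dihydroxy-4-methoxyphenyl)-3,6,8-trimethoxy-4H-chromen-4-one, is a flavone. Ring A is fully oxygenated (5-OH, 6-OMe, 7-OH, 8-OMe next to the ring oxygen O1), ring C carries a methoxy group at C3, and ring B is a 3',5'-dihydroxy-4'-methoxyphenyl group on C2. It has no stereocentre, so there is nothing to set and nothing that could direct; the difficulty is regiochemical throughout. Four hydroxyl and four methoxy groups sit on eight different oxygens, and a late selective methylation of a polyphenol cannot be trusted to tell them apart. Each methoxy group should therefore enter as such, and each future hydroxyl should travel as an ether that comes off last without touching the methyl ethers. Ring A is hexasubstituted: no C–H is left for late substitution, and the bond from C4a to the carbonyl carbon C4 has to be formed between two ortho oxygen substituents. The fragile parts are the free electron-rich phenols, which oxidise easily, and the pyranone, whose C2 is open to nucleophiles and to ring opening in strong base, so the last steps have to be mild. The structure offers two handles: C4 is a carbonyl carbon held between C4a and C3 while C2 and C3 stand at the oxidation level of an alkyne, so C4 can be brought in as carbon monoxide between a ring A aryl iodide and a ring B arylacetylene. Once O1 is masked like O5 and O7, ring A also has a mirror plane through C4a and C7, so the two oxygens ortho to C4a are equivalent and ring C can be closed through either.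

## Retrosynthesis

**15 from 14 (four O–benzyl bonds).** All four phenols of 15 are traced back to benzyl ethers in 14. Benzyl is chosen over methoxymethyl or silyl groups because it survives base, copper and palladium catalysis and electrophilic iodine, and leaves by neutral hydrogenolysis that does not touch aryl methyl ethers or the chromone. The forward step only has to cleave benzylic C–O bonds.

**14 from 13 (C3–OMe bond).** The 3-methoxy group is cut at the C3–O bond to the 3-iodoflavone 13. The neighbouring option, oxidising a 3-unsubstituted flavone at C3, needs strong base or an oxidant on a very electron-rich molecule. The iodide comes for free from the ring closure and turns the problem into a copper-catalysed C–O coupling. The forward reaction must substitute iodine faster than alkoxide attacks C2, which is why a carbonate-buffered, ligand-accelerated protocol is planned instead of free sodium methoxide.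

**13 from 12 (O1–C2 bond, with C3–I).** Ring C is opened at O1–C2 to the alkynone 12. Electrophilic iodine activates the triple bond, one of the two equivalent ortho benzyloxy oxygens closes in a 6-endo-dig manner, and the benzyl group is lost from the oxonium ion. A base-mediated closure of a free ortho-hydroxy alkynone would compete with 5-exo closure to an aurone and would leave C3 unfunctionalised. The iodocyclization fixes the ring size and leaves iodine at C3. Because ring A of 12 is symmetric, no regiochemical question arises. The precursor is acyclic between the two arenes and much simpler.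

**12 from 5, 11 and 10 (C4a–C4 and C4–C3 bonds).** Both bonds to the carbonyl carbon are cut at once: the aryl iodide 5, carbon monoxide 11 and the terminal alkyne 10 are joined by a carbonylative Sonogashira coupling. The alternatives are less attractive:
- Friedel–Crafts acylation of 4 with an arylpropiolic acid derivative needs acid, which benzyl ethers on such an electron-rich ring tolerate poorly.
- Addition of an acetylide to a ring A aldehyde followed by oxidation costs two extra steps.
- Acyl Sonogashira coupling needs a doubly ortho-substituted benzoyl chloride.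

The three-component coupling is the most convergent, and the crowding at C4a, a handicap elsewhere, helps here because it slows direct alkynylation relative to CO insertion. The forward reaction must achieve oxidative addition at a hindered, electron-rich C–I bond and carbonylation before acetylide transfer. A copper-free protocol under moderate CO pressure is planned for that reason.

**5 from 4, 3, 2 and 1 (C–I, two C–OMe, three O–benzyl bonds).** The iodide 5 is traced to the pentaalkoxybenzene 4, whose single C–H is the only site for electrophilic iodination. The two methoxy groups of 4 are cut at the aryl–O bonds to the dibromide 3 (Ullmann-type methoxylation). 3 arises from the tribenzyl ether 2 by double bromination, and 2 from phloroglucinol 1. Every intermediate is symmetric, so no isomers can form. Two C–H bonds of 2 are turned into C–OMe and the third into C–I, which is exactly the pattern of ring A.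

**10 from 9, 8, 7 and 6 (alkyne carbon, redox adjustment, two O–benzyl bonds).** The alkyne 10 is cut at the triple bond to the aldehyde 9 (one-carbon homologation). 9 comes from the ester 7 through the alcohol 8, and 7 by benzylation of methyl 3,5-dihydroxy-4-methoxybenzoate 6. Compound 6 already carries the 4'-methoxy group between two free phenols, so ring B needs no selective alkylation.

## Roads not taken

**Alternative 1:** Ring A is built from an open chain.
- Cut: the bond between C4a and C8a of ring A. The precursor is dimethyl 2,4-dimethoxy-3,5-dioxoheptanedioate (A2).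
- Key step: under a magnesium alkoxide, the enolate of the methylene group of A2 attacks the remote ester carbonyl. Loss of methanol and enolisation give methyl 2,4,6-trihydroxy-3,5-dimethoxybenzoate (A1).
- Merits: the chain fixes the oxygenation pattern of ring A, so no hindered copper coupling on an arene is needed, and A1 already carries the future C4 as its ester carbon. In these two respects the route is as good as or better than the chosen one.
- Weak points: A2 is a labile, highly enolised tricarbonyl compound with two α-methoxy ketones; it is not commercial and would need several Claisen steps. Its cyclisation competes with O-acylation to a hydroxypyranone and with retro-Claisen cleavage. A1 then needs protection, and a doubly ortho-substituted benzoate must be converted into an ω-methoxy ketone before ring C and the 3-methoxy group can be made by an Allan–Robinson or Baker–Venkataraman sequence. Ring B also enters late and linearly.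
- Comparison: the chosen plan reaches the ring A block 5 in four steps from phloroglucinol and forms C4 and both of its ring bonds in one convergent step.

**Alternative 2:** Ring A is annulated onto a preformed pyranone.
- Cut: the C8–C8a bond and, before it, the bond from C4a to C5. The precursors are the pyranone A6 (2-[3,5-bis(benzyloxy)-4-methoxyphenyl]-3-methoxy-4H-pyran-4-one), the mixed squaric ester A5 (3-tert-butoxy-4-methoxycyclobut-3-ene-1,2-dione) and their adduct, the 4-hydroxycyclobutenone A4.
- Key step: a Moore rearrangement. On heating in a high-boiling aromatic solvent A4 opens to a dienylketene that closes onto C6 of the pyranone and tautomerises to the hydroquinone A3, 2-[3,5-bis(benzyloxy)-4-methoxyphenyl]-7-tert-butoxy-5,8-dihydroxy-3,6-dimethoxychromen-4-one.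
- Merits: ring A forms under neutral thermal conditions with all four oxygens differentiated. The 3-methoxy group is present from the start, so no iodide has to be exchanged at C3; this is better than the chosen plan. The hydrogen-bonded 5-OH should allow selective methylation of 8-OH.
- Weak points: A6 is itself a multistep target. Its metalation at C5 and not at C6 is not secured and would probably require a 5-halo derivative and halogen–metal exchange next to the pyranone carbonyl. The addition to A5 must choose the carbonyl next to the methoxy-bearing carbon, otherwise the 6- and 7-substituents are exchanged. A3 is an air-sensitive hydroquinone. Methylation, loss of the tert-butyl group and hydrogenolysis still follow.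
- Comparison: the chosen plan relies on the symmetry of ring A, which removes every regiochemical decision, and on two building blocks made in four routine steps each.

**Alternative 3:** Ring C is closed by acylation of ring A.
- Cut: the C4–C4a bond. The precursor is the acrylic acid A8, (2E)-3-[3,5-bis(benzyloxy)-2,4-dimethoxyphenoxy]-3-[3,5-bis(benzyloxy)-4-methoxyphenyl]-2-methoxyprop-2-enoic acid, which comes from the phenol A9 (3,5-bis(benzyloxy)-2,4-dimethoxyphenol).
- Key step: A8, activated as a mixed anhydride with a perfluorinated carboxylic anhydride, acylates the only C–H of ring A in a Friedel–Crafts closure. The product A7, 5,7-bis(benzyloxy)-2-[3,5-bis(benzyloxy)-4-methoxyphenyl]-3,6,8-trimethoxychromen-4-one, is identical with compound 14.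
- Merits: A7 is one hydrogenolysis away from the target, whereas the chosen key product 12 is three steps away, so the end game is shorter. The acylation site is unambiguous.
- Weak points: A9 is an unsymmetrical ring A block with one free phenol, two benzyl ethers and two methyl ethers, which takes the desymmetrisation that the chosen plan avoids. A8 is a tetrasubstituted enol ether whose carboxyl group must be cis to the aryloxy group; conjugate additions of phenols to arylpropiolates do not guarantee this geometry, and the α-methoxy group has to be introduced as well. The strongly acidic acylating medium threatens benzyl ethers on electron-rich rings through cleavage and C-benzylation.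
- Comparison: the chosen plan has a longer end game but uses symmetric, easily made precursors, has no alkene geometry to control and exposes the benzyl ethers to no strong acid.

Key step: step 9

Assumption: phloroglucinol is used in its anhydrous form, and in step 10 the benzyl group lost from the ring-closing oxygen is taken to leave as benzyl chloride.

## Route

Step 1
Reactants: 1 phloroglucinol (benzene-1,3,5-triol)
Product: 2 1,3,5-tris(benzyloxy)benzene
Conditions: BnBr (3.3 equiv), K2CO3, DMF, 0 °C → rt
Reagents that add atoms: benzyl bromide, BrCc1ccccc1
Why: Williamson etherification of the three phenols; a carbonate base in a dipolar aprotic solvent favours O- over C-benzylation of the phloroglucinol anion, which is the competing path.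

Step 2
Reactants: 2 1,3,5-tris(benzyloxy)benzene
Product: 3 1,3,5-tris(benzyloxy)-2,4-dibromobenzene
Conditions: NBS (2.05 equiv), CH2Cl2/MeCN, −20 → 0 °C
Reagents that add atoms: N-bromosuccinimide, O=C1CCC(=O)N1Br
Why: Electrophilic aromatic bromination of a ring in which each C–H is activated by three alkoxy groups; each bromine lowers the reactivity of the ring, so two equivalents at low temperature should stop at the dibromide.

Step 3
Reactants: 3 1,3,5-tris(benzyloxy)-2,4-dibromobenzene
Product: 4 1,3,5-tris(benzyloxy)-2,4-dimethoxybenzene
Conditions: NaOMe (8 equiv, in MeOH), CuI (30 mol %), DMF, 110 °C, argon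
Reagents that add atoms: sodium methoxide, C[O-].[Na+]
Why: Ullmann-type copper-catalysed methoxylation of aryl bromides, a reaction that tolerates alkoxy groups on both ortho positions; benzyl aryl ethers are inert to methoxide.

Step 4
Reactants: 4 1,3,5-tris(benzyloxy)-2,4-dimethoxybenzene
Product: 5 1,3,5-tris(benzyloxy)-2-iodo-4,6-dimethoxybenzene
Conditions: NIS (1.1 equiv), CF3CO2H (10 mol %), MeCN, 0 °C → rt, dark
Reagents that add atoms: N-iodosuccinimide, O=C1CCC(=O)N1I
Why: Electrophilic aromatic iodination at the only C–H of a pentaalkoxybenzene; the mild iodine source should avoid oxidation of the ring to a quinone.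

Step 5
Reactants: 6 methyl 3,5-dihydroxy-4-methoxybenzoate
Product: 7 methyl 3,5-bis(benzyloxy)-4-methoxybenzoate
Conditions: BnBr (2.4 equiv), K2CO3, DMF, 60 °C
Reagents that add atoms: benzyl bromide, BrCc1ccccc1
Why: Williamson etherification of the two equivalent phenols; the ester and the aryl methyl ether are untouched.

Step 6
Reactants: 7 methyl 3,5-bis(benzyloxy)-4-methoxybenzoate
Product: 8 [3,5-bis(benzyloxy)-4-methoxyphenyl]methanol
Conditions: LiAlH4, THF, 0 °C → rt; H2O, aq NaOH work-up
Reagents that add atoms: none
Why: Hydride reduction of an aryl ester to the benzylic alcohol; benzyl and methyl ethers are inert.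

Step 7
Reactants: 8 [3,5-bis(benzyloxy)-4-methoxyphenyl]methanol
Product: 9 3,5-bis(benzyloxy)-4-methoxybenzaldehyde
Conditions: activated MnO2 (excess), CH2Cl2, rt
Reagents that add atoms: none
Why: Heterogeneous MnO2 oxidation of a benzylic alcohol, which stops cleanly at the aldehyde.

Step 8
Reactants: 9 3,5-bis(benzyloxy)-4-methoxybenzaldehyde
Product: 10 1,3-bis(benzyloxy)-5-ethynyl-2-methoxybenzene
Conditions: dimethyl (1-diazo-2-oxopropyl)phosphonate, K2CO3, MeOH/THF, 0 °C → rt
Reagents that add atoms: dimethyl (1-diazo-2-oxopropyl)phosphonate (Ohira–Bestmann reagent), CC(=O)C(=[N+]=[N-])P(=O)(OC)OC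
Why: Seyferth–Gilbert homologation in the Ohira–Bestmann variant: methanolysis of the reagent gives the diazomethylphosphonate anion, which adds to the aldehyde, eliminates phosphate and nitrogen and gives the terminal alkyne by 1,2-shift; the carbonate conditions suit a non-enolisable aryl aldehyde.

Step 9
Reactants: 5 1,3,5-tris(benzyloxy)-2-iodo-4,6-dimethoxybenzene; 10 1,3-bis(benzyloxy)-5-ethynyl-2-methoxybenzene; 11 carbon monoxide
Product: 12 3-[3,5-bis(benzyloxy)-4-methoxyphenyl]-1-[2,4,6-tris(benzyloxy)-3,5-dimethoxyphenyl]prop-2-yn-1-one
Conditions: PdCl2(PPh3)2 (5 mol %), Et3N (3 equiv), CO (5 bar), THF, 60 °C, no copper salt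
Reagents that add atoms: none
Why: The reaction is a palladium-catalysed carbonylative Sonogashira coupling, the closest known reaction type being the three-component coupling of aryl iodides, carbon monoxide and terminal alkynes to alkynones. PdCl2(PPh3)2 is reduced in the flask to zerovalent palladium, which inserts into the C–I bond of 5; CO then binds and the aryl group migrates to it, forming the C4a–C4 bond in an aroyl palladium species. Alkyne 10, deprotonated by Et3N at the metal, is transferred as its acetylide, and reductive elimination forms the C4–C3 bond and returns zerovalent palladium. No ring is closed and no stereocentre is formed. The selectivity needed is carbonylative over direct coupling: the two ortho benzyloxy groups crowd the aryl palladium centre and slow acetylide transfer there, whereas the small CO ligand still inserts, the electron-rich aryl group migrates readily, and the resulting aroyl complex holds the metal one atom further from the ortho substituents. Leaving out a copper co-catalyst keeps the acetylide concentration low, which further disfavours direct alkynylation and suppresses Glaser dimerisation of 10, and moderate CO pressure keeps insertion fast without blocking oxidative addition. Benzyl ethers, methyl ethers and the product alkynone are inert to Et3N.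

Step 10
Reactants: 12 3-[3,5-bis(benzyloxy)-4-methoxyphenyl]-1-[2,4,6-tris(benzyloxy)-3,5-dimethoxyphenyl]prop-2-yn-1-one
Product: 13 5,7-bis(benzyloxy)-2-[3,5-bis(benzyloxy)-4-methoxyphenyl]-3-iodo-6,8-dimethoxy-4H-chromen-4-one
Conditions: ICl (1.2 equiv), CH2Cl2, −78 °C; aq Na2S2O3 work-up
Reagents that add atoms: iodine monochloride, ClI
Why: Dealkylative electrophilic iodocyclization of an ortho-alkoxyaryl alkynone: the iodonium-activated triple bond is attacked at the ring B-bearing carbon by an ortho ether oxygen in a 6-endo-dig closure, and chloride removes the benzyl group from the oxonium ion. The two ortho benzyloxy groups are equivalent, so one product is expected, and ring A has no C–H that could be iodinated.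

Step 11
Reactants: 13 5,7-bis(benzyloxy)-2-[3,5-bis(benzyloxy)-4-methoxyphenyl]-3-iodo-6,8-dimethoxy-4H-chromen-4-one
Product: 14 5,7-bis(benzyloxy)-2-[3,5-bis(benzyloxy)-4-methoxyphenyl]-3,6,8-trimethoxy-4H-chromen-4-one
Conditions: CuI (10 mol %), 3,4,7,8-tetramethyl-1,10-phenanthroline (20 mol %), Cs2CO3 (2 equiv), MeOH (5 equiv), toluene, 80 °C
Reagents that add atoms: methanol, CO
Why: Ullmann-type copper-catalysed C–O coupling of an alkenyl iodide with an aliphatic alcohol; carbonate as base keeps the standing concentration of methoxide low, which limits attack at C2 of the pyranone, and flavone nuclei are known to survive copper-mediated methoxylation of ring halides.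

Step 12
Reactants: 14 5,7-bis(benzyloxy)-2-[3,5-bis(benzyloxy)-4-methoxyphenyl]-3,6,8-trimethoxy-4H-chromen-4-one
Product: 15 5,7-dihydroxy-2-(3,5-dihydroxy-4-methoxyphenyl)-3,6,8-trimethoxy-4H-chromen-4-one (5,7,3',5'-tetrahydroxy-3,6,8,4'-tetramethoxyflavone)
Conditions: H2 (1 atm), 10% Pd/C, EtOAc/MeOH, rt
Reagents that add atoms: none
Why: Hydrogenolysis of the four benzyl aryl ethers over palladium on carbon; aryl and enol methyl ethers and the chromone double bond are not reduced under these conditions, so the four phenols should be freed in one operation.

## Compound list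

1 | phloroglucinol (benzene-1,3,5-triol) | Oc1cc(O)cc(O)c1 | starting material
2 | 1,3,5-tris(benzyloxy)benzene | c1ccc(COc2cc(OCc3ccccc3)cc(OCc3ccccc3)c2)cc1 | intermediate
3 | 1,3,5-tris(benzyloxy)-2,4-dibromobenzene | Brc1c(OCc2ccccc2)cc(OCc2ccccc2)c(Br)c1OCc1ccccc1 | intermediate
4 | 1,3,5-tris(benzyloxy)-2,4-dimethoxybenzene | COc1c(OCc2ccccc2)cc(OCc2ccccc2)c(OC)c1OCc1ccccc1 | intermediate
5 | 1,3,5-tris(benzyloxy)-2-iodo-4,6-dimethoxybenzene | Ic1c(OCc2ccccc2)c(OC)c(OCc2ccccc2)c(OC)c1OCc1ccccc1 | intermediate
6 | methyl 3,5-dihydroxy-4-methoxybenzoate | COC(=O)c1cc(O)c(OC)c(O)c1 | starting material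
7 | methyl 3,5-bis(benzyloxy)-4-methoxybenzoate | COC(=O)c1cc(OCc2ccccc2)c(OC)c(OCc2ccccc2)c1 | intermediate
8 | [3,5-bis(benzyloxy)-4-methoxyphenyl]methanol | OCc1cc(OCc2ccccc2)c(OC)c(OCc2ccccc2)c1 | intermediate
9 | 3,5-bis(benzyloxy)-4-methoxybenzaldehyde | O=Cc1cc(OCc2ccccc2)c(OC)c(OCc2ccccc2)c1 | intermediate
10 | 1,3-bis(benzyloxy)-5-ethynyl-2-methoxybenzene | C#Cc1cc(OCc2ccccc2)c(OC)c(OCc2ccccc2)c1 | intermediate
11 | carbon monoxide | [C-]#[O+] | starting material
12 | 3-[3,5-bis(benzyloxy)-4-methoxyphenyl]-1-[2,4,6-tris(benzyloxy)-3,5-dimethoxyphenyl]prop-2-yn-1-one | O=C(C#Cc1cc(OCc2ccccc2)c(OC)c(OCc2ccccc2)c1)c1c(OCc2ccccc2)c(OC)c(OCc2ccccc2)c(OC)c1OCc1ccccc1 | intermediate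
13 | 5,7-bis(benzyloxy)-2-[3,5-bis(benzyloxy)-4-methoxyphenyl]-3-iodo-6,8-dimethoxy-4H-chromen-4-one | COc1c(OCc2ccccc2)cc(cc1OCc1ccccc1)-c1oc2c(OC)c(OCc3ccccc3)c(OC)c(OCc3ccccc3)c2c(=O)c1I | intermediate
14 | 5,7-bis(benzyloxy)-2-[3,5-bis(benzyloxy)-4-methoxyphenyl]-3,6,8-trimethoxy-4H-chromen-4-one | COc1c(OCc2ccccc2)cc(cc1OCc1ccccc1)-c1oc2c(OC)c(OCc3ccccc3)c(OC)c(OCc3ccccc3)c2c(=O)c1OC | intermediate
15 | 5,7-dihydroxy-2-(3,5-dihydroxy-4-methoxyphenyl)-3,6,8-trimethoxy-4H-chromen-4-one | COc1c(O)cc(-c2oc3c(OC)c(O)c(OC)c(O)c3c(=O)c2OC)cc1O | target

## Step count and risk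

Total step count: 12. Longest linear sequence: 8 steps (steps 1–4 and 9–12; the ring B branch, steps 5–8 and 9–12, is equally long).

**Step 9 (key step).**
- Risk: oxidative addition at the crowded, electron-rich C–I bond may be slow under CO, so that the catalyst is lost as inactive palladium carbonyl species before turnover. Acetylide transfer may also overtake CO insertion and give the diarylalkyne, or the alkyne may dimerise.
- Fallback: the same two bonds to C4 are formed one after the other without palladium. Starting from 5, iodine–lithium exchange (n-BuLi, THF, −78 °C) and trapping with DMF would give 2,4,6-tris(benzyloxy)-3,5-dimethoxybenzaldehyde F1. The lithium acetylide of 10 (n-BuLi, THF, −78 °C) would add to it to give racemic 3-[3,5-bis(benzyloxy)-4-methoxyphenyl]-1-[2,4,6-tris(benzyloxy)-3,5-dimethoxyphenyl]prop-2-yn-1-ol F2. Oxidation with MnO2 in CH2Cl2 returns to the route at 12.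

**Step 11.**
- Risk: alkoxide may attack C2 of the 3-iodochromone, with opening of the pyranone and ring contraction, and iodine may be lost reductively under the copper conditions.
- Fallback: the oxygen is introduced as an electrophile instead. Starting from 13, iodine–magnesium exchange (iPrMgCl·LiCl, THF, −40 °C), borylation with B(OMe)3 and oxidation (H2O2, aq NaHCO3) would give 5,7-bis(benzyloxy)-2-[3,5-bis(benzyloxy)-4-methoxyphenyl]-3-hydroxy-6,8-dimethoxy-4H-chromen-4-one F3. Methylation (MeI, K2CO3, acetone) returns to the route at 14.

**Step 10.**
- Risk: the benzyl ether oxygen, more hindered than the usual methyl ether, may close sluggishly, so that iodination of ring B at C2'/C6' or simple addition of ICl across the triple bond competes.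
- Fallback: closure and iodination are separated. Starting from 12, chelation-controlled removal of one ortho benzyl group (BCl3, 1.1 equiv, CH2Cl2, −78 °C) would give 1-[2,4-bis(benzyloxy)-6-hydroxy-3,5-dimethoxyphenyl]-3-[3,5-bis(benzyloxy)-4-methoxyphenyl]prop-2-yn-1-one F4. Nucleophile-catalysed 6-endo cyclisation (DMAP, DMF, rt) would give 5,7-bis(benzyloxy)-2-[3,5-bis(benzyloxy)-4-methoxyphenyl]-6,8-dimethoxy-4H-chromen-4-one F5. Lithiation at C3 (LiN(iPr)2, THF, −78 °C) and quenching with I2 returns to the route at 13.

**Step 3.**
- Risk: reductive loss of bromine may compete with substitution, and the second coupling may stall because the bromide is flanked by two benzyloxy groups.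
- Fallback: the oxygen is introduced as hydroxide under palladium catalysis and methylated afterwards. Starting from 3, hydroxylation (Pd2(dba)3, tBuXPhos, KOH, dioxane/H2O, 100 °C) would give 2,4,6-tris(benzyloxy)benzene-1,3-diol F6. Methylation (Me2SO4, K2CO3, acetone) returns to the route at 4.

## Further compounds

F1 | step 9 | 2,4,6-tris(benzyloxy)-3,5-dimethoxybenzaldehyde | O=Cc1c(OCc2ccccc2)c(OC)c(OCc2ccccc2)c(OC)c1OCc1ccccc1
F2 | step 9 | 3-[3,5-bis(benzyloxy)-4-methoxyphenyl]-1-[2,4,6-tris(benzyloxy)-3,5-dimethoxyphenyl]prop-2-yn-1-ol (racemic) | OC(C#Cc1cc(OCc2ccccc2)c(OC)c(OCc2ccccc2)c1)c1c(OCc2ccccc2)c(OC)c(OCc2ccccc2)c(OC)c1OCc1ccccc1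
F3 | step 11 | 5,7-bis(benzyloxy)-2-[3,5-bis(benzyloxy)-4-methoxyphenyl]-3-hydroxy-6,8-dimethoxy-4H-chromen-4-one | COc1c(OCc2ccccc2)cc(cc1OCc1ccccc1)-c1oc2c(OC)c(OCc3ccccc3)c(OC)c(OCc3ccccc3)c2c(=O)c1O
F4 | step 10 | 1-[2,4-bis(benzyloxy)-6-hydroxy-3,5-dimethoxyphenyl]-3-[3,5-bis(benzyloxy)-4-methoxyphenyl]prop-2-yn-1-one | O=C(C#Cc1cc(OCc2ccccc2)c(OC)c(OCc2ccccc2)c1)c1c(O)c(OC)c(OCc2ccccc2)c(OC)c1OCc1ccccc1
F5 | step 10 | 5,7-bis(benzyloxy)-2-[3,5-bis(benzyloxy)-4-methoxyphenyl]-6,8-dimethoxy-4H-chromen-4-one | COc1c(OCc2ccccc2)cc(cc1OCc1ccccc1)-c1cc(=O)c2c(OCc3ccccc3)c(OC)c(OCc3ccccc3)c(OC)c2o1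
F6 | step 3 | 2,4,6-tris(benzyloxy)benzene-1,3-diol | Oc1c(OCc2ccccc2)cc(OCc2ccccc2)c(O)c1OCc1ccccc1
A1 | alternative 1 | methyl 2,4,6-trihydroxy-3,5-dimethoxybenzoate | COC(=O)c1c(O)c(OC)c(O)c(OC)c1O
A2 | alternative 1 | dimethyl 2,4-dimethoxy-3,5-dioxoheptanedioate (mixture of stereoisomers) | COC(=O)CC(=O)C(OC)C(=O)C(OC)C(=O)OC
A3 | alternative 2 | 2-[3,5-bis(benzyloxy)-4-methoxyphenyl]-7-tert-butoxy-5,8-dihydroxy-3,6-dimethoxychromen-4-one | COc1c(OCc2ccccc2)cc(cc1OCc1ccccc1)-c1oc2c(O)c(OC(C)(C)C)c(OC)c(O)c2c(=O)c1OC
A4 | alternative 2 | 2-[3,5-bis(benzyloxy)-4-methoxyphenyl]-5-(3-tert-butoxy-1-hydroxy-2-methoxy-4-oxocyclobut-2-en-1-yl)-3-methoxy-4H-pyran-4-one (racemic) | COc1c(OCc2ccccc2)cc(cc1OCc1ccccc1)-c1occ(C2(O)C(=O)C(OC(C)(C)C)=C2OC)c(=O)c1OC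
A5 | alternative 2 | 3-tert-butoxy-4-methoxycyclobut-3-ene-1,2-dione | CC(C)(C)OC1=C(OC)C(=O)C1=O
A6 | alternative 2 | 2-[3,5-bis(benzyloxy)-4-methoxyphenyl]-3-methoxy-4H-pyran-4-one | COc1c(OCc2ccccc2)cc(cc1OCc1ccccc1)-c1occc(=O)c1OC
A7 | alternative 3 | 5,7-bis(benzyloxy)-2-[3,5-bis(benzyloxy)-4-methoxyphenyl]-3,6,8-trimethoxychromen-4-one | COc1c(OCc2ccccc2)cc(cc1OCc1ccccc1)-c1oc2c(OC)c(OCc3ccccc3)c(OC)c(OCc3ccccc3)c2c(=O)c1OC
A8 | alternative 3 | (2E)-3-[3,5-bis(benzyloxy)-2,4-dimethoxyphenoxy]-3-[3,5-bis(benzyloxy)-4-methoxyphenyl]-2-methoxyprop-2-enoic acid | OC(=O)/C(OC)=C(\Oc1cc(OCc2ccccc2)c(OC)c(OCc2ccccc2)c1OC)c1cc(OCc2ccccc2)c(OC)c(OCc2ccccc2)c1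
A9 | alternative 3 | 3,5-bis(benzyloxy)-2,4-dimethoxyphenol | COc1c(O)cc(OCc2ccccc2)c(OC)c1OCc1ccccc1
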